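## Analysis of the target

The target 26 is a 2,3-trans dihydroflavonol. A benzene ring A is fused to a dihydropyranone ring C, which carries the catechol ring B on C2 and a hydroxyl on C3; a ten-carbon chain sits on C6 of ring A. The chain is a hydrated geranyl group with an (E)-trisubstituted alkene and a terminal tertiary alcohol. It holds no stereocentre, but its alkene geometry must be carried through unchanged. The only stereocentres are C2 and C3, both R, vicinal and trans. C3 lies α to the C4 ketone and C2 is benzylic and bonded to O1, so base can epimerise C3 by enolisation and scramble C2 by β-elimination of O1. The catechol and the 5,7-dihydroxylated ring A oxidise readily as phenoxides. The alkene and tertiary alcohol sit next to two phenols and would cyclise or ionise in strong acid, so the last steps must be close to neutral. The hard points are placing the chain on C6 and not on C8, which are nearly equivalent nucleophilic positions of a preformed ring A, and keeping C2 and C3 intact while ring A is made. The strategy rests on the substitution pattern of ring A: oxygen on C5, C7 and C8a, with the chain on C6 between two oxygens. C5–C6–C7–C8 is thus the carbon chain of a 2-alkylated acetoacetate, and C4a=C8a is the enol ether double bond of a dihydropyranone that already is ring C.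

## Retrosynthetic reasoning

**26 to 25.** The three O–Si bonds on O3, O3' and O4' are cut last. Silyl ethers are the only masks for the catechol and the C3 hydroxyl that come off under buffered fluoride, without base (ring opening of ring C) and without strong acid (side chain). The 5-OH, 7-OH and the tertiary alcohol are already free in 25.

**25 to 11 and 22 (key disconnection).** C4a–C5 and C8–C8a are cut. These two bonds split ring A into the C4a=C8a unit, present in ring C building block 11 with both stereocentres in place, and the four-carbon unit C5–C8 of diene 22, which carries the C5 and C7 oxygens and the chain on its C2. The chain-bearing carbon can only end up between C5 and C7, so the 6 versus 8 question is answered by connectivity. The forward reaction is a (4+2) cycloaddition followed by two eliminations, one from C5 (the mixed ketal) and one across C4a–C8a. For the second elimination the group on C4a must leave cis to the C8a hydrogen, which no carbonyl acidifies. A halide cannot do this, but a sulfoxide eliminates thermally through exactly that syn geometry and also activates the dienophile. This is why 11 carries a phenylsulfinyl group on C5.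

**11 to 10 to 8.** The S–O bond and then the C5–S bond are cut. C5 of vinylogous ester 8 is its nucleophilic carbon, so sulfur is introduced electrophilically and oxidised once.

**8 to 7 to 5.** The O–Si bond and then the C3–O bond are cut. C3 is the only enolisable position of 5, and the C2 aryl group directs the oxidant to the opposite face, which gives the trans ketol 7.

**5 to 2 and 3.** C2–C3 and O1–C6 of the pyranone are cut in a hetero-Diels–Alder sense. This is the one catalyst-controlled step: it sets C2, and C3 then follows from C2. Aldehyde 2 comes from 1 by silylation.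

**22 to 20 to 19.** Three O–Si bonds are cut, leading back to keto ester 19 by the usual two-stage silylation.

**19 to 17 and 16.** The C–C bond between the acetoacetate α-carbon of 17 and the allylic carbon of bromide 16 is cut, an enolate alkylation.

**16 to 15 to 12.** The C–Br bond and then the tertiary C–O bond are cut. Chemoselective Markovnikov hydration of the remote alkene of geranyl acetate 12 gives the chain with the (E) alkene intact.

## Alternatives that were turned down

**Alternative 1:** The disconnection is C2–C3 of ring C. In the forward step Rh2(PTTL)4, dirhodium tetrakis[N-phthaloyl-tert-leucinate] (divalent rhodium; the enantiomer that gives the 2S product), decomposes diazo ketone A1 to a carbene on C3. The carbene inserts into the benzylic C–H bond of the ring B benzyl ether and gives flavanone A2 with C2 set.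
- For: ring A is never built, so no aromatisation has to be invented, and the C–H bond is activated by both oxygen and aryl. On this point it is stronger than the chosen route.
- Against: the ether oxygen sits where the carbene can form a five-membered oxonium ylide, and a 1,2-shift from that ylide would contract the ring in competition with the 1,6-insertion.
- Against: A2 still lacks the C3 hydroxyl. Introducing it by enolate chemistry on a flavanone invites β-elimination of O1 and loss of the C2 configuration.
- Against: A1 needs a ring A in which three oxygens are differentiated and the chain is placed para to the benzyl ether. That is the same regiochemical problem the chosen route removes by construction.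
- Comparison: the step count would be similar or higher. The chosen route offers both stereocentres secured before its risky step.

**Alternative 2:** The disconnections are O1–C8a and C4–C4a. In the forward step CsF releases an aryne from silylaryl triflate A3, the alkoxide of anti-aldol ester A4 adds at C8a, and the C4a aryl anion attacks the ester to give A5.
- For: it is the most convergent plan, and both stereocentres come from a well-established aldol. It is stronger than the chosen route on convergence.
- Against: a β-alkoxide of an aldol ester under fluoride can undergo retro-aldol cleavage and epimerisation, and protonation of the aryl anion stops the sequence at the aryl ether.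
- Against: the free tertiary alcohol and the alkene are further aryne traps.
- Against: A3 is a pentasubstituted arene that again requires a regiodefined ring A.
- Against: five methoxymethyl ethers must be removed with acid, which the side chain next to two phenols tolerates poorly.
- Comparison: the chosen route uses only fluoride-labile groups and takes ring A from an acetoacetate.

**Alternative 3:** The disconnection is C3–C4. In the forward step a chiral triazolium-derived carbene converts the aryl aldehyde of racemic dialdehyde A6 into an acyl anion equivalent that adds to the aliphatic aldehyde while C2 racemises, giving A7.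
- For: both stereocentres are set in one catalytic step and the C3 hydroxyl emerges free. It is stronger than the chosen route on stereochemical economy.
- Against: the aryl aldehyde is flanked by two ortho oxygens and is electron-rich, so the carbene should prefer the aliphatic aldehyde. That would give the isomeric acyloin or self-condensation.
- Against: the base must racemise C2 of A6 quickly but leave the product, which has the same acidic positions and an aryloxy leaving group, untouched.
- Against: aryl silyl ethers are labile to that base, and A6 again needs a regiodefined ring A.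
- Comparison: the chosen route separates stereocontrol (steps 2 and 3, established reactions) from ring construction.

Key step: step 12

Assumption: (S)-BINOL with Ti(OiPr)4 is taken to direct addition to the Si face of aldehyde 2, as in related additions to aryl aldehydes; if the opposite sense is found, (R)-BINOL is used.

Remark: stereo-elements that are destroyed later are formed as mixtures and left unspecified. These are C5/C6 of 9, sulfur of 11, C2 of 19, the enol ether geometry of 20 to 22, and C4a/C5/C8a/sulfur of 23.

Abbreviations: TBS = tert-butyldimethylsilyl; TMS = trimethylsilyl; Ar = 3,4-bis(TBS-oxy)phenyl.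

## Route

Step 1
Reactants: 1 3,4-dihydroxybenzaldehyde
Product: 2 3,4-bis(TBS-oxy)benzaldehyde
Conditions: TBSCl, imidazole, DMF, rt
Reagents that add atoms: tert-butyldimethylsilyl chloride, CC(C)(C)[Si](C)(C)Cl
Why: Standard silylation of both phenols; the aryl silyl ethers should survive the Lewis acid, base, oxidant and heat used up to step 12 and leave with fluoride at the end.

Step 2
Reactants: 2 3,4-bis(TBS-oxy)benzaldehyde; 3 (E)-1-methoxy-3-(trimethylsilyloxy)buta-1,3-diene
Product: 5 (2S)-2-Ar-2,3-dihydro-4H-pyran-4-one, via silylated aldol adduct 4 (not isolated)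
Conditions: (S)-BINOL (20 mol%), Ti(OiPr)4 (10 mol%), 4 Å MS, Et2O, −20 °C; then CF3CO2H, CH2Cl2, 0 °C
Reagents that add atoms: none
Why: Catalytic enantioselective hetero-Diels–Alder reaction in its Mukaiyama aldol–cyclisation form, well established for aryl aldehydes; the chiral titanium–BINOL complex directs the diene to the Si face of the aldehyde and so sets C2, and acid closes the ring with loss of methanol.

Step 3
Reactants: 5 (2S)-2-Ar-2,3-dihydro-4H-pyran-4-one
Product: 7 (2R,3R)-2-Ar-3-hydroxy-2,3-dihydro-4H-pyran-4-one (2,3-trans), via sodium enolate 6 (not isolated)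
Conditions: NaN(SiMe3)2, THF, −78 °C; 2-(phenylsulfonyl)-3-phenyloxaziridine, −78 °C; aq NH4Cl, −78 °C
Reagents that add atoms: 2-(phenylsulfonyl)-3-phenyloxaziridine, O=S(=O)(c1ccccc1)N1OC1c1ccccc1
Why: Enolate hydroxylation with an N-sulfonyloxaziridine; C3 is the only enolisable position, and oxygen should be delivered to the enolate face opposite the C2 aryl group, giving the 2,3-trans ketol, which is also the more stable diastereomer.

Step 4
Reactants: 7 (2R,3R)-2-Ar-3-hydroxy-2,3-dihydro-4H-pyran-4-one
Product: 8 (2R,3R)-2-Ar-3-(TBS-oxy)-2,3-dihydro-4H-pyran-4-one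
Conditions: TBSOTf, 2,6-lutidine, CH2Cl2, −78 → 0 °C
Reagents that add atoms: tert-butyldimethylsilyl triflate, CC(C)(C)[Si](C)(C)OS(=O)(=O)C(F)(F)F
Why: Silylation of a hindered secondary alcohol with the silyl triflate and a weak hindered base that should not enolise the ketone; the ether blocks C3–O and reduces the acidity of H3 by shielding.

Step 5
Reactants: 8 (2R,3R)-2-Ar-3-(TBS-oxy)-2,3-dihydro-4H-pyran-4-one
Product: 10 (2R,3R)-2-Ar-3-(TBS-oxy)-5-(phenylthio)-2,3-dihydro-4H-pyran-4-one, via chloro sulfide adduct 9 (not isolated)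
Conditions: PhSCl, CH2Cl2, −78 °C; then Et3N, −78 → 0 °C
Reagents that add atoms: benzenesulfenyl chloride, ClSc1ccccc1
Why: Electrophilic sulfenylation of the enol ether carbon C5 by addition of the sulfenyl chloride across C5=C6 and base-induced loss of HCl, the sequence by which enol ethers and enone-type glycals are functionalised at this carbon; at −78 °C the silyloxyarene is far less nucleophilic than the vinylogous ester.

Step 6
Reactants: 10 (2R,3R)-2-Ar-3-(TBS-oxy)-5-(phenylthio)-2,3-dihydro-4H-pyran-4-one
Product: 11 (2R,3R)-2-Ar-3-(TBS-oxy)-5-(phenylsulfinyl)-2,3-dihydro-4H-pyran-4-one (both configurations at sulfur)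
Conditions: mCPBA (1.0 equiv), NaHCO3, CH2Cl2, −78 → −40 °C
Reagents that add atoms: 3-chloroperbenzoic acid, O=C(OO)c1cccc(Cl)c1
Why: Sulfide-to-sulfoxide oxidation held at the sulfoxide by stoichiometry and temperature; the electron-poor C5=C6 bond should not be epoxidised, and the sulfur configuration is immaterial because sulfur is lost in step 12.

Step 7
Reactants: 12 geranyl acetate
Product: 15 (E)-3,7-dimethyloct-2-ene-1,7-diol, via organomercurial 13 (not isolated), via hydroxy acetate 14 (not isolated)
Conditions: Hg(OAc)2, THF–H2O, rt; NaBH4, aq NaOH, 0 °C; then NaOH, MeOH, rt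
Reagents that add atoms: water, O
Why: Oxymercuration–demercuration hydrates the remote, more electron-rich trisubstituted alkene in the Markovnikov sense, while the alkene next to the acetate is deactivated inductively; the acetate is then saponified in the same flask and the (E) alkene is not touched.

Step 8
Reactants: 15 (E)-3,7-dimethyloct-2-ene-1,7-diol
Product: 16 (E)-8-bromo-2,6-dimethyloct-6-en-2-ol
Conditions: NBS, Me2S, CH2Cl2, −30 → 0 °C; used at once
Reagents that add atoms: N-bromosuccinimide, O=C1CCC(=O)N1Br
Why: Corey–Kim bromination is selective for allylic alcohols; SN2 displacement of the primary alkoxysulfonium ion by bromide keeps the (E) geometry and leaves the tertiary alcohol alone.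

Step 9
Reactants: 17 methyl acetoacetate; 16 (E)-8-bromo-2,6-dimethyloct-6-en-2-ol
Product: 19 methyl (E)-2-acetyl-9-hydroxy-5,9-dimethyldec-4-enoate, via sodium acetoacetate enolate 18 (not isolated)
Conditions: NaH (1.9 equiv), 17 (2.0 equiv), THF, 0 °C; then 16, 0 °C → rt
Reagents that add atoms: none
Why: C-alkylation of the acetoacetate enolate by SN2 at the primary allylic bromide; the excess of 17 limits dialkylation, and the stabilised enolate is not basic enough to deprotonate the tertiary alcohol.

Step 10
Reactants: 19 methyl (E)-2-acetyl-9-hydroxy-5,9-dimethyldec-4-enoate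
Product: 20 methyl (4E)-5,9-dimethyl-2-[1-(TMS-oxy)ethylidene]-9-(TMS-oxy)dec-4-enoate
Conditions: Me3SiCl, Et3N, toluene, rt, 48 h
Reagents that add atoms: chlorotrimethylsilane, C[Si](C)(C)Cl
Why: O-silylation of the β-keto ester enol, the first stage of the standard route to 1,3-bis(silyloxy)dienes; the tertiary alcohol is silylated under the same conditions, and any that remains free is silylated in step 11 by the excess base and chlorosilane.

Step 11
Reactants: 20 methyl (4E)-5,9-dimethyl-2-[1-(TMS-oxy)ethylidene]-9-(TMS-oxy)dec-4-enoate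
Product: 22 1-methoxy-1,3-bis(TMS-oxy)-2-[(E)-3,7-dimethyl-7-(TMS-oxy)oct-2-enyl]buta-1,3-diene, via lithium dienolate 21 (not isolated)
Conditions: LiN(iPr)2, THF, −78 °C; Me3SiCl, −78 → 0 °C; filtered under argon, used crude
Reagents that add atoms: chlorotrimethylsilane, C[Si](C)(C)Cl
Why: γ-Deprotonation of the silyl enol ether and O-silylation of the ester dienolate, the established second stage for 2-alkyl-1-alkoxy-1,3-bis(silyloxy)dienes.

Step 12
Reactants: 11 (2R,3R)-2-Ar-3-(TBS-oxy)-5-(phenylsulfinyl)-2,3-dihydro-4H-pyran-4-one; 22 1-methoxy-1,3-bis(TMS-oxy)-2-[(E)-3,7-dimethyl-7-(TMS-oxy)oct-2-enyl]buta-1,3-diene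
Product: 25 (2R,3R)-2-Ar-3-(TBS-oxy)-5,7-dihydroxy-6-[(E)-7-hydroxy-3,7-dimethyloct-2-enyl]-2,3-dihydro-4H-chromen-4-one, via sulfinyl cycloadduct 23 (not isolated), via silylated flavanonol 24 (not isolated)
Conditions: 22 (3 equiv), toluene, 80 → 110 °C, sealed tube; then PPTS, MeOH, rt
Reagents that add atoms: none
Why: Proposed new method: the CH2 terminus of diene 22 (future C8), its most nucleophilic carbon, bonds to C6 of 11, which is β both to the ketone and to the sulfinyl group, and the ketene acetal carbon (future C5) then bonds to the sulfinyl-bearing C5 in a concerted but asynchronous (4+2) cycloaddition that forms C8–C8a and C4a–C5 and closes ring A as a six-membered carbocycle by intermolecular annulation onto ring C (cycloadduct 23). Because the addition is suprafacial, the sulfinyl group on C4a and the hydrogen on C8a are cis, the arrangement required for the thermal syn-elimination of a sulfoxide, so C4a=C8a should form on further heating without base. The C5 mixed ketal then collapses with loss of methoxytrimethylsilane, the resulting cross-conjugated dienone tautomerises to phenol 24, and methanolysis frees O7 and the side-chain alcohol to give 25. The closest known reaction types are the cycloaddition–aromatisation of 1-alkoxy-1,3-bis(silyloxy)dienes with halogenated quinones and the use of vinyl sulfoxides and α-sulfinyl enones as alkyne equivalents in Diels–Alder reactions; a 5-sulfinyl-2,3-dihydropyran-4-one has not been used as the dienophile. A halogen on C5 was not chosen because halide would have to leave from C4a syn to a C8a hydrogen that no carbonyl group acidifies, and base would instead expel O1 and open ring C. No lasting stereocentre is formed, since C4a, C5 and C8a all end up sp2, and C2 and C3 should stay untouched because the medium contains neither base nor Lewis acid. The step needs regioselectivity (CH2 terminus to C8a, chain-bearing side next to C5), which the matched polarisation of diene and dienophile secures, and it needs cycloaddition to outrun silyl transfer from the ketene acetal to the sulfinyl oxygen, which the non-polar solvent and the absence of a Lewis acid are chosen to favour.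

Step 13
Reactants: 25 (2R,3R)-2-Ar-3-(TBS-oxy)-5,7-dihydroxy-6-[(E)-7-hydroxy-3,7-dimethyloct-2-enyl]-2,3-dihydro-4H-chromen-4-one
Product: 26 (2R,3R)-2-(3,4-dihydroxyphenyl)-3,5,7-trihydroxy-6-[(E)-7-hydroxy-3,7-dimethyloct-2-enyl]-2,3-dihydro-4H-chromen-4-one
Conditions: HF·pyridine, pyridine, THF, 0 °C → rt
Reagents that add atoms: none
Why: Fluoride cleavage of two aryl and one secondary silyl ether under buffered, weakly acidic conditions; no phenoxide is formed, so ring C should not open and the catechol should not oxidise, and the medium is too mild to ionise the tertiary alcohol or cyclise the chain onto the neighbouring phenols.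

## Compound list

1 | 3,4-dihydroxybenzaldehyde | O=Cc1ccc(O)c(O)c1 | starting material
2 | 3,4-bis(TBS-oxy)benzaldehyde | O=Cc1ccc(O[Si](C)(C)C(C)(C)C)c(O[Si](C)(C)C(C)(C)C)c1 | intermediate
3 | (E)-1-methoxy-3-(trimethylsilyloxy)buta-1,3-diene | CO/C=C/C(=C)O[Si](C)(C)C | starting material
4 | silylated aldol adduct, (1E,5S)-5-Ar-1-methoxy-5-(TMS-oxy)pent-1-en-3-one | CO/C=C/C(=O)C[C@H](O[Si](C)(C)C)c1ccc(O[Si](C)(C)C(C)(C)C)c(O[Si](C)(C)C(C)(C)C)c1 | intermediate
5 | (2S)-2-Ar-2,3-dihydro-4H-pyran-4-one | O=C1C[C@@H](c2ccc(O[Si](C)(C)C(C)(C)C)c(O[Si](C)(C)C(C)(C)C)c2)OC=C1 | intermediate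
6 | sodium enolate, sodium (2S)-2-Ar-2H-pyran-4-olate | [Na+].[O-]C1=C[C@@H](c2ccc(O[Si](C)(C)C(C)(C)C)c(O[Si](C)(C)C(C)(C)C)c2)OC=C1 | intermediate
7 | (2R,3R)-2-Ar-3-hydroxy-2,3-dihydro-4H-pyran-4-one | O=C1[C@H](O)[C@@H](c2ccc(O[Si](C)(C)C(C)(C)C)c(O[Si](C)(C)C(C)(C)C)c2)OC=C1 | intermediate
8 | (2R,3R)-2-Ar-3-(TBS-oxy)-2,3-dihydro-4H-pyran-4-one | O=C1[C@H](O[Si](C)(C)C(C)(C)C)[C@@H](c2ccc(O[Si](C)(C)C(C)(C)C)c(O[Si](C)(C)C(C)(C)C)c2)OC=C1 | intermediate
9 | chloro sulfide adduct, (2R,3R)-2-Ar-3-(TBS-oxy)-6-chloro-5-(phenylthio)tetrahydro-4H-pyran-4-one (C5, C6 unassigned) | O=C1[C@H](O[Si](C)(C)C(C)(C)C)[C@@H](c2ccc(O[Si](C)(C)C(C)(C)C)c(O[Si](C)(C)C(C)(C)C)c2)OC(Cl)C1Sc1ccccc1 | intermediate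
10 | (2R,3R)-2-Ar-3-(TBS-oxy)-5-(phenylthio)-2,3-dihydro-4H-pyran-4-one | O=C1[C@H](O[Si](C)(C)C(C)(C)C)[C@@H](c2ccc(O[Si](C)(C)C(C)(C)C)c(O[Si](C)(C)C(C)(C)C)c2)OC=C1Sc1ccccc1 | intermediate
11 | (2R,3R)-2-Ar-3-(TBS-oxy)-5-(phenylsulfinyl)-2,3-dihydro-4H-pyran-4-one (both configurations at sulfur) | O=C1[C@H](O[Si](C)(C)C(C)(C)C)[C@@H](c2ccc(O[Si](C)(C)C(C)(C)C)c(O[Si](C)(C)C(C)(C)C)c2)OC=C1S(=O)c1ccccc1 | intermediate
12 | geranyl acetate | CC(=O)OC/C=C(\C)CCC=C(C)C | starting material
13 | organomercurial, (E)-6-(acetoxymercurio)-7-hydroxy-3,7-dimethyloct-2-enyl acetate | CC(=O)OC/C=C(\C)CCC([Hg]OC(C)=O)C(C)(C)O | intermediate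
14 | hydroxy acetate, (E)-7-hydroxy-3,7-dimethyloct-2-enyl acetate | CC(=O)OC/C=C(\C)CCCC(C)(C)O | intermediate
15 | (E)-3,7-dimethyloct-2-ene-1,7-diol | OC/C=C(\C)CCCC(C)(C)O | intermediate
16 | (E)-8-bromo-2,6-dimethyloct-6-en-2-ol | BrC/C=C(\C)CCCC(C)(C)O | intermediate
17 | methyl acetoacetate | COC(=O)CC(C)=O | starting material
18 | sodium acetoacetate enolate (sodium enolate of 17) | [Na+].COC(=O)C=C(C)[O-] | intermediate
19 | methyl (E)-2-acetyl-9-hydroxy-5,9-dimethyldec-4-enoate (racemic at C2) | COC(=O)C(C/C=C(\C)CCCC(C)(C)O)C(C)=O | intermediate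
20 | methyl (4E)-5,9-dimethyl-2-[1-(TMS-oxy)ethylidene]-9-(TMS-oxy)dec-4-enoate | COC(=O)C(C/C=C(\C)CCCC(C)(C)O[Si](C)(C)C)=C(C)O[Si](C)(C)C | intermediate
21 | lithium dienolate of 20 | [Li+].COC([O-])=C(C/C=C(\C)CCCC(C)(C)O[Si](C)(C)C)C(=C)O[Si](C)(C)C | intermediate
22 | 1-methoxy-1,3-bis(TMS-oxy)-2-[(E)-3,7-dimethyl-7-(TMS-oxy)oct-2-enyl]buta-1,3-diene | COC(O[Si](C)(C)C)=C(C/C=C(\C)CCCC(C)(C)O[Si](C)(C)C)C(=C)O[Si](C)(C)C | intermediate
23 | sulfinyl cycloadduct, (2R,3R)-2-Ar-3-(TBS-oxy)-5-methoxy-4a-(phenylsulfinyl)-5,7-bis(TMS-oxy)-6-[(E)-3,7-dimethyl-7-(TMS-oxy)oct-2-enyl]-2,3,4a,5,8,8a-hexahydro-4H-chromen-4-one (cis ring fusion) | COC1(O[Si](C)(C)C)C(C/C=C(\C)CCCC(C)(C)O[Si](C)(C)C)=C(O[Si](C)(C)C)CC2O[C@H](c3ccc(O[Si](C)(C)C(C)(C)C)c(O[Si](C)(C)C(C)(C)C)c3)[C@@H](O[Si](C)(C)C(C)(C)C)C(=O)C12S(=O)c1ccccc1 | intermediate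
24 | silylated flavanonol, (2R,3R)-2-Ar-3-(TBS-oxy)-5-hydroxy-7-(TMS-oxy)-6-[(E)-3,7-dimethyl-7-(TMS-oxy)oct-2-enyl]-2,3-dihydro-4H-chromen-4-one | C/C(=C\Cc1c(O[Si](C)(C)C)cc2c(c1O)C(=O)[C@H](O[Si](C)(C)C(C)(C)C)[C@@H](c1ccc(O[Si](C)(C)C(C)(C)C)c(O[Si](C)(C)C(C)(C)C)c1)O2)CCCC(C)(C)O[Si](C)(C)C | intermediate
25 | (2R,3R)-2-Ar-3-(TBS-oxy)-5,7-dihydroxy-6-[(E)-7-hydroxy-3,7-dimethyloct-2-enyl]-2,3-dihydro-4H-chromen-4-one | C/C(=C\Cc1c(O)cc2c(c1O)C(=O)[C@H](O[Si](C)(C)C(C)(C)C)[C@@H](c1ccc(O[Si](C)(C)C(C)(C)C)c(O[Si](C)(C)C(C)(C)C)c1)O2)CCCC(C)(C)O | intermediate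
26 | (2R,3R)-2-(3,4-dihydroxyphenyl)-3,5,7-trihydroxy-6-[(E)-7-hydroxy-3,7-dimethyloct-2-enyl]-2,3-dihydro-4H-chromen-4-one | C/C(=C\Cc1c(O)cc2c(c1O)C(=O)[C@H](O)[C@@H](c1ccc(O)c(O)c1)O2)CCCC(C)(C)O | target

## Step count and risk

Total: 13 steps. Longest linear sequence: 8 steps (steps 1 to 6, 12 and 13); the diene branch (steps 7 to 11) has 5 steps.

**Step 12 (key step, Proposed new method).** Four things may go wrong. The push-pull dienophile may react too slowly, so that the diene decomposes first. Silyl transfer from the ketene acetal to the sulfinyl oxygen may start a Pummerer-type reduction of sulfur. The annulation may stop after the first C–C bond, as conjugate addition without ring closure. The sulfenic acid set free may attack the excess diene or the electron-rich ring A.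

The fallback uses known chemistry and gives up the construction of ring A. It sets out from bromide 16 and arrives directly at target 26. Commercial (2R,3R)-taxifolin is C-alkylated with 16 under the conditions long used for C-prenylation of 5,7-dihydroxyflavanones (NaOMe, MeOH, 0 °C → rt, short contact time). The C6 isomer 26 is separated by chromatography from the C8 isomer and the O-alkyl ethers. Regioselectivity is poor, but both stereocentres come from the chiral pool. This fallback makes no compound that is not already listed (F0).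

**Step 3.** The enolate may expel O1 by β-elimination and open the ring before it is oxidised, and facial selectivity may be incomplete. The fallback avoids a free enolate. It sets out from 5: oxidation with Mn(OAc)3 in hot benzene, the known α'-acetoxylation of dihydropyranones trans to the C2 substituent, should give (2R,3R)-2-Ar-4-oxo-3,4-dihydro-2H-pyran-3-yl acetate F1. Mild methanolysis (catalytic K2CO3, MeOH, 0 °C) then returns to the route at 7.

**Step 5.** The sulfenyl chloride may also attack the silyloxyarene, or the chloro adduct may ionise at C6 and degrade. The fallback sets out from 8: bromination with NBS in CH2Cl2 at 0 °C, the known α-halogenation of dihydropyranones, should give (2R,3R)-2-Ar-5-bromo-3-(TBS-oxy)-2,3-dihydro-4H-pyran-4-one F2. Palladium-catalysed C–S coupling with thiophenol (Pd2(dba)3, Xantphos, iPr2NEt, dioxane, 90 °C) then returns to the route at 10.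

**Step 2.** The electron-rich aldehyde may react slowly and with eroded enantioselectivity. The fallback sets C2 by an aldol reaction and sets out from 2.
- A Lewis-base-catalysed aldol addition of 1-methoxy-1-(trimethylsilyloxy)ethene (SiCl4, chiral bisphosphoramide, CH2Cl2, −78 °C; the enantiomer that gives the S alcohol) should give methyl (3S)-3-Ar-3-hydroxypropanoate F3.
- MeNHOMe·HCl with iPrMgCl converts it into (3S)-3-Ar-3-hydroxy-N-methoxy-N-methylpropanamide F4.
- An excess of HC≡CMgBr gives (5S)-5-Ar-5-hydroxypent-1-yn-3-one F5.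
- AgOTf-catalysed 6-endo cyclisation of the hydroxy ynone returns to the route at 5.

## Further compounds

F0 | step 12 | none | none
F1 | step 3 | (2R,3R)-2-Ar-4-oxo-3,4-dihydro-2H-pyran-3-yl acetate | O=C1[C@H](OC(C)=O)[C@@H](c2ccc(O[Si](C)(C)C(C)(C)C)c(O[Si](C)(C)C(C)(C)C)c2)OC=C1
F2 | step 5 | (2R,3R)-2-Ar-5-bromo-3-(TBS-oxy)-2,3-dihydro-4H-pyran-4-one | O=C1[C@H](O[Si](C)(C)C(C)(C)C)[C@@H](c2ccc(O[Si](C)(C)C(C)(C)C)c(O[Si](C)(C)C(C)(C)C)c2)OC=C1Br
F3 | step 2 | methyl (3S)-3-Ar-3-hydroxypropanoate | COC(=O)C[C@H](O)c1ccc(O[Si](C)(C)C(C)(C)C)c(O[Si](C)(C)C(C)(C)C)c1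
F4 | step 2 | (3S)-3-Ar-3-hydroxy-N-methoxy-N-methylpropanamide | CON(C)C(=O)C[C@H](O)c1ccc(O[Si](C)(C)C(C)(C)C)c(O[Si](C)(C)C(C)(C)C)c1
F5 | step 2 | (5S)-5-Ar-5-hydroxypent-1-yn-3-one | C#CC(=O)C[C@H](O)c1ccc(O[Si](C)(C)C(C)(C)C)c(O[Si](C)(C)C(C)(C)C)c1
A1 | alternative 1 | 2-diazo-1-{2-[3,4-bis(TBS-oxy)benzyloxy]-4,6-bis(TBS-oxy)-5-[(E)-3,7-dimethyl-7-(triethylsilyloxy)oct-2-enyl]phenyl}ethanone | C/C(=C\Cc1c(O[Si](C)(C)C(C)(C)C)cc(OCc2ccc(O[Si](C)(C)C(C)(C)C)c(O[Si](C)(C)C(C)(C)C)c2)c(C(=O)C=[N+]=[N-])c1O[Si](C)(C)C(C)(C)C)CCCC(C)(C)O[Si](CC)(CC)CC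
A2 | alternative 1 | (2S)-5,7,3',4'-tetrakis-O-TBS-6-[(E)-3,7-dimethyl-7-(triethylsilyloxy)oct-2-enyl]eriodictyol | C/C(=C\Cc1c(O[Si](C)(C)C(C)(C)C)cc2c(c1O[Si](C)(C)C(C)(C)C)C(=O)C[C@@H](c1ccc(O[Si](C)(C)C(C)(C)C)c(O[Si](C)(C)C(C)(C)C)c1)O2)CCCC(C)(C)O[Si](CC)(CC)CC
A3 | alternative 2 | 4-[(E)-7-hydroxy-3,7-dimethyloct-2-enyl]-3,5-bis(methoxymethoxy)-2-(trimethylsilyl)phenyl trifluoromethanesulfonate | C/C(=C\Cc1c(OCOC)cc(OS(=O)(=O)C(F)(F)F)c([Si](C)(C)C)c1OCOC)CCCC(C)(C)O
A4 | alternative 2 | methyl (2R,3R)-3-[3,4-bis(methoxymethoxy)phenyl]-3-hydroxy-2-(methoxymethoxy)propanoate | COC(=O)[C@H](OCOC)[C@@H](c1ccc(OCOC)c(OCOC)c1)O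
A5 | alternative 2 | (2R,3R)-3,5,7,3',4'-pentakis-O-(methoxymethyl) ether of 26 | C/C(=C\Cc1c(OCOC)cc2c(c1OCOC)C(=O)[C@H](OCOC)[C@@H](c1ccc(OCOC)c(OCOC)c1)O2)CCCC(C)(C)O
A6 | alternative 3 | 2-{1-[3,4-bis(TBS-oxy)phenyl]-2-oxoethoxy}-4,6-bis(TBS-oxy)-5-[(E)-7-hydroxy-3,7-dimethyloct-2-enyl]benzaldehyde (racemic) | C/C(=C\Cc1c(O[Si](C)(C)C(C)(C)C)cc(OC(C=O)c2ccc(O[Si](C)(C)C(C)(C)C)c(O[Si](C)(C)C(C)(C)C)c2)c(C=O)c1O[Si](C)(C)C(C)(C)C)CCCC(C)(C)O
A7 | alternative 3 | (2R,3R)-5,7,3',4'-tetrakis-O-TBS ether of 26 | C/C(=C\Cc1c(O[Si](C)(C)C(C)(C)C)cc2c(c1O[Si](C)(C)C(C)(C)C)C(=O)[C@H](O)[C@@H](c1ccc(O[Si](C)(C)C(C)(C)C)c(O[Si](C)(C)C(C)(C)C)c1)O2)CCCC(C)(C)O
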